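The plan rests on opening the 2,2-dimethylpyran ring at O2'–C2'' and C3'–C4''. This leads back to an aryl 1,1-dimethylpropargyl ether on the complete (3R)-isoflavan. The precursor is the 8-formyl-5-methoxyisoflavan with MOM groups on O7 and O4' and the propargyl unit on O2'. Heating it should build the ring in one neutral operation through a [3,3] shift, a hydrogen shift and an oxa-6π closure. The step exploits ring B: of the two carbons ortho to O2', C1' carries chroman C3 and only C3' bears hydrogen, while capped O4' cannot compete in the closure. C3 is set earlier by an Evans alkylation, and C8 is marked by an early bromine.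

Key step: step 18

Remark: the SMILES string encodes 3R. Isoflavan numbering is used (O1, C2, C3, C4, C4a, C5–C8, C8a; ring B primed; pyran atoms C2'', C3'', C4'').

Step 1
Reactants: 1 2,4,6-trihydroxybenzaldehyde
Product: 2 2,6-dihydroxy-4-(methoxymethoxy)benzaldehyde
Conditions: MOMCl (1.0 equiv), i-Pr2NEt (1.1 equiv), THF, 0 °C
Reagents that add atoms: chloromethyl methyl ether (MOMCl), COCCl
Why: The 4-OH is the only hydroxyl not hydrogen-bonded to the formyl oxygen and is the most acidic, so one equivalent of MOMCl should give a chemoselective Williamson-type O-alkylation there.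

Step 2
Reactants: 2 2,6-dihydroxy-4-(methoxymethoxy)benzaldehyde
Product: 3 2-hydroxy-6-methoxy-4-(methoxymethoxy)benzaldehyde
Conditions: MeI (1.05 equiv), K2CO3 (1.1 equiv), acetone, rt
Reagents that add atoms: iodomethane, CI
Why: Williamson O-methylation of one of the two equivalent ortho hydroxyls leaves the other as a stronger chelate to the aldehyde, which should stop the reaction at the monoether.

Step 3
Reactants: 3 2-hydroxy-6-methoxy-4-(methoxymethoxy)benzaldehyde
Product: 4 3-bromo-2-hydroxy-6-methoxy-4-(methoxymethoxy)benzaldehyde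
Conditions: NBS (1.0 equiv), CH2Cl2, −20 → 0 °C
Reagents that add atoms: N-bromosuccinimide, O=C1CCC(=O)N1Br
Why: Electrophilic aromatic bromination should take C3, the carbon ortho to the chelated phenol and para to the methoxy group, because C5 is crowded by two alkoxy groups, and this puts the halogen on the future C8 before ring B can compete.

Step 4
Reactants: 4 3-bromo-2-hydroxy-6-methoxy-4-(methoxymethoxy)benzaldehyde
Product: 5 2-(allyloxy)-3-bromo-6-methoxy-4-(methoxymethoxy)benzaldehyde
Conditions: allyl bromide, K2CO3, DMF, 50 °C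
Reagents that add atoms: allyl bromide, C=CCBr
Why: Williamson etherification masks the future O1 as an allyl ether, which is orthogonal to the MOM and benzyl groups and can later be removed without touching the aryl bromide.

Step 5
Reactants: 5 2-(allyloxy)-3-bromo-6-methoxy-4-(methoxymethoxy)benzaldehyde
Product: 6 [2-(allyloxy)-3-bromo-6-methoxy-4-(methoxymethoxy)phenyl]methanol
Conditions: NaBH4, MeOH–THF, 0 °C
Reagents that add atoms: none
Why: Borohydride 1,2-reduction of the aldehyde is chemoselective, since the aryl bromide, the allyl ether and the acetal are inert to NaBH4.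

Step 6
Reactants: 6 [2-(allyloxy)-3-bromo-6-methoxy-4-(methoxymethoxy)phenyl]methanol
Product: 8 2-(allyloxy)-3-bromo-6-methoxy-4-(methoxymethoxy)benzyl bromide, via benzylic mesylate 7 (not isolated)
Conditions: MsCl, Et3N, THF, −40 °C; then LiBr, THF, −40 → 0 °C; used crude at once
Reagents that add atoms: lithium bromide, [Li+].[Br-]
Why: Mesylation followed by SN2 displacement with bromide avoids free HBr, which would cleave the MOM group, and the product is carried on directly because its three alkoxy groups make it prone to ionise.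

Step 7
Reactants: 9 2,4-dihydroxyphenylacetic acid
Product: 10 6-hydroxybenzofuran-2(3H)-one
Conditions: p-TsOH·H2O (cat.), toluene, reflux, Dean–Stark
Reagents that add atoms: none
Why: Acid-catalysed lactonisation is possible only for the hydroxyl ortho to the acetic acid chain, so the five-membered lactone tells the two phenols of ring B apart.

Step 8
Reactants: 10 6-hydroxybenzofuran-2(3H)-one
Product: 11 6-(methoxymethoxy)benzofuran-2(3H)-one
Conditions: MOMCl, i-Pr2NEt, CH2Cl2, 0 °C
Reagents that add atoms: chloromethyl methyl ether (MOMCl), COCCl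
Why: The sole free phenol, the future O4', undergoes Williamson-type O-alkylation with MOMCl, and a mild amine base is chosen to spare the lactone.

Step 9
Reactants: 11 6-(methoxymethoxy)benzofuran-2(3H)-one
Product: 13 2-[2-(benzyloxy)-4-(methoxymethoxy)phenyl]acetic acid, via disodium phenoxide carboxylate 12 (not isolated)
Conditions: NaOH (3 equiv), H2O–EtOH, rt; BnBr, 60 °C; then 1 M HCl to pH 4, 0 °C
Reagents that add atoms: sodium hydroxide, [Na+].[OH-]; benzyl bromide, BrCc1ccccc1
Why: Saponification of the lactone frees the ortho phenoxide, whose Williamson benzylation outruns that of the carboxylate, and any benzyl ester formed is hydrolysed by the excess hydroxide.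

Step 10
Reactants: 13 2-[2-(benzyloxy)-4-(methoxymethoxy)phenyl]acetic acid; 14 (4R)-4-benzyl-1,3-oxazolidin-2-one
Product: 16 (4R)-4-benzyl-3-{2-[2-(benzyloxy)-4-(methoxymethoxy)phenyl]acetyl}-1,3-oxazolidin-2-one, via mixed pivalic anhydride 15 (not isolated)
Conditions: t-BuCOCl, Et3N, THF, −20 °C; then 14, LiCl, −20 °C → rt
Reagents that add atoms: none
Why: N-Acylation of the oxazolidinone through the mixed pivalic anhydride is the standard entry to Evans imides, with attack at the less hindered arylacetyl carbonyl.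

Step 11
Reactants: 16 (4R)-4-benzyl-3-{2-[2-(benzyloxy)-4-(methoxymethoxy)phenyl]acetyl}-1,3-oxazolidin-2-one; 8 2-(allyloxy)-3-bromo-6-methoxy-4-(methoxymethoxy)benzyl bromide
Product: 18 (4R)-4-benzyl-3-{(2R)-3-[2-(allyloxy)-3-bromo-6-methoxy-4-(methoxymethoxy)phenyl]-2-[2-(benzyloxy)-4-(methoxymethoxy)phenyl]propanoyl}-1,3-oxazolidin-2-one, via sodium Z-enolate 17 (not isolated)
Conditions: NaN(SiMe3)2, THF, −78 °C; then 8, −78 → −30 °C
Reagents that add atoms: none
Why: In this Evans asymmetric alkylation the chelated Z-enolate is shielded on one face by the benzyl group at C4 of the (R)-auxiliary, so the benzylic bromide should add from the opposite face and set the (2R) centre that becomes C3.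

Step 12
Reactants: 18 the alkylated imide
Product: 19 (2R)-3-[2-(allyloxy)-3-bromo-6-methoxy-4-(methoxymethoxy)phenyl]-2-[2-(benzyloxy)-4-(methoxymethoxy)phenyl]propan-1-ol
Conditions: LiBH4, Et2O–THF, 0 °C
Reagents that add atoms: none
Why: Hydride reduction of the exocyclic imide carbonyl by LiBH4 releases the auxiliary and gives the primary alcohol under conditions that do not epimerise α-aryl centres, while the aryl bromide and all ethers are inert.

Step 13
Reactants: 19 (2R)-3-[2-(allyloxy)-3-bromo-6-methoxy-4-(methoxymethoxy)phenyl]-2-[2-(benzyloxy)-4-(methoxymethoxy)phenyl]propan-1-ol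
Product: 20 2-{(2R)-2-[2-(benzyloxy)-4-(methoxymethoxy)phenyl]-3-hydroxypropyl}-6-bromo-3-methoxy-5-(methoxymethoxy)phenol
Conditions: Pd(PPh3)4 (5 mol %), morpholine, THF, rt
Reagents that add atoms: none
Why: Tsuji–Trost deallylation by zerovalent palladium passes the allyl group to morpholine at room temperature, where the hindered, electron-rich aryl bromide should not undergo oxidative addition.

Step 14
Reactants: 20 2-{(2R)-2-[2-(benzyloxy)-4-(methoxymethoxy)phenyl]-3-hydroxypropyl}-6-bromo-3-methoxy-5-(methoxymethoxy)phenol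
Product: 21 (3R)-3-[2-(benzyloxy)-4-(methoxymethoxy)phenyl]-8-bromo-5-methoxy-7-(methoxymethoxy)chroman
Conditions: PPh3, DIAD, THF, 0 °C → rt
Reagents that add atoms: none
Why: Intramolecular Mitsunobu etherification (6-exo-tet) joins the only free phenol to the primary carbon, so ring C closes without touching the adjacent stereocentre.

Step 15
Reactants: 21 (3R)-3-[2-(benzyloxy)-4-(methoxymethoxy)phenyl]-8-bromo-5-methoxy-7-(methoxymethoxy)chroman
Product: 23 (3R)-3-[2-(benzyloxy)-4-(methoxymethoxy)phenyl]-5-methoxy-7-(methoxymethoxy)chroman-8-carbaldehyde, via C8 aryllithium 22 (not isolated)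
Conditions: n-BuLi, THF, −78 °C; DMF, −78 → 0 °C; then H2O
Reagents that add atoms: N,N-dimethylformamide, CN(C)C=O
Why: Bromine–lithium exchange is faster than any directed lithiation at −78 °C and fixes the carbanion at C8, where formylation with DMF gives the aldehyde free of C6 or ring B isomers.

Step 16
Reactants: 23 (3R)-3-[2-(benzyloxy)-4-(methoxymethoxy)phenyl]-5-methoxy-7-(methoxymethoxy)chroman-8-carbaldehyde
Product: 24 (3R)-3-[2-hydroxy-4-(methoxymethoxy)phenyl]-5-methoxy-7-(methoxymethoxy)chroman-8-carbaldehyde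
Conditions: H2 (1 atm), 10% Pd/C, EtOAc, rt
Reagents that add atoms: none
Why: Catalytic hydrogenolysis cleaves the aryl benzyl ether quickly, whereas the aldehyde, deactivated by three ortho and para oxygen donors, should be reduced far more slowly at one atmosphere.

Step 17
Reactants: 24 (3R)-3-[2-hydroxy-4-(methoxymethoxy)phenyl]-5-methoxy-7-(methoxymethoxy)chroman-8-carbaldehyde; 25 3-chloro-3-methylbut-1-yne
Product: 26 (3R)-5-methoxy-7-(methoxymethoxy)-3-[4-(methoxymethoxy)-2-(2-methylbut-3-yn-2-yloxy)phenyl]chroman-8-carbaldehyde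
Conditions: CuCl2·2H2O (1 mol %), DBU, MeCN, 0 °C → rt
Reagents that add atoms: none
Why: Copper-catalysed propargylic etherification runs through a copper acetylide that loses chloride to an electrophilic allenylidene-type species, which the only free phenoxide, O2', attacks at the tertiary carbon.

Step 18
Reactants: 26 (3R)-5-methoxy-7-(methoxymethoxy)-3-[4-(methoxymethoxy)-2-(2-methylbut-3-yn-2-yloxy)phenyl]chroman-8-carbaldehyde
Product: 30 (3R)-5-methoxy-7-(methoxymethoxy)-3-[5-(methoxymethoxy)-2,2-dimethyl-2H-chromen-8-yl]chroman-8-carbaldehyde, via allenyl dienone 27 (not isolated), via o-allenylphenol 28 (not isolated), via o-quinone methide 29 (not isolated)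
Conditions: o-xylene (degassed, 0.05 M), 140 °C, Ar
Reagents that add atoms: none
Why: The aryl propargyl Claisen rearrangement carries the alkyne terminus from O2' to C3', forms C3'–C4'' and gives allenyl dienone 27, which enolises to o-allenylphenol 28. A 1,5-hydrogen shift from the phenol oxygen to the central allene carbon produces o-quinone methide 29, and a thermal disrotatory oxa-6π electrocyclisation closes the six-membered pyran ring by forming O2'–C2''. This is the classical thermal conversion of aryl 1,1-dimethylpropargyl ethers into 2,2-dimethyl-2H-chromenes, and the gem-dimethyl group lowers the temperature it needs. Regioselectivity is required between C3' and C1': a shift to C1' gives a dienone with a quaternary carbon that cannot enolise and returns to 26, so only the C3' channel drains. The MOM group on O4' leaves O2' as the sole oxygen able to close onto the dienone, which fixes the angular fusion. No stereocentre is formed, and C3, which is neither acidic nor involved, should keep its R configuration in the neutral medium.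

Step 19
Reactants: 30 (3R)-5-methoxy-7-(methoxymethoxy)-3-[5-(methoxymethoxy)-2,2-dimethyl-2H-chromen-8-yl]chroman-8-carbaldehyde
Product: 31 (3R)-7-hydroxy-3-(5-hydroxy-2,2-dimethyl-2H-chromen-8-yl)-5-methoxychroman-8-carbaldehyde (CNP0272344.1)
Conditions: 2 M aq HCl, THF–i-PrOH, 45 °C
Reagents that add atoms: none
Why: Acid-catalysed acetal hydrolysis removes both MOM groups, the one on O7 assisted by the neighbouring formyl group, under conditions mild enough for 2,2-dimethylchromenes.

Compound list
1 | 2,4,6-trihydroxybenzaldehyde | O=Cc1c(O)cc(O)cc1O | starting material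
2 | 2,6-dihydroxy-4-(methoxymethoxy)benzaldehyde | O=Cc1c(O)cc(OCOC)cc1O | intermediate
3 | 2-hydroxy-6-methoxy-4-(methoxymethoxy)benzaldehyde | COc1cc(OCOC)cc(O)c1C=O | intermediate
4 | 3-bromo-2-hydroxy-6-methoxy-4-(methoxymethoxy)benzaldehyde | COc1cc(OCOC)c(Br)c(O)c1C=O | intermediate
5 | 2-(allyloxy)-3-bromo-6-methoxy-4-(methoxymethoxy)benzaldehyde | COc1cc(OCOC)c(Br)c(OCC=C)c1C=O | intermediate
6 | [2-(allyloxy)-3-bromo-6-methoxy-4-(methoxymethoxy)phenyl]methanol | COc1cc(OCOC)c(Br)c(OCC=C)c1CO | intermediate
7 | 2-(allyloxy)-3-bromo-6-methoxy-4-(methoxymethoxy)benzyl methanesulfonate (formed in the flask) | COc1cc(OCOC)c(Br)c(OCC=C)c1COS(C)(=O)=O | intermediate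
8 | 2-(allyloxy)-3-bromo-6-methoxy-4-(methoxymethoxy)benzyl bromide | COc1cc(OCOC)c(Br)c(OCC=C)c1CBr | intermediate
9 | 2,4-dihydroxyphenylacetic acid | OC(=O)Cc1ccc(O)cc1O | starting material
10 | 6-hydroxybenzofuran-2(3H)-one | O=C1Cc2ccc(O)cc2O1 | intermediate
11 | 6-(methoxymethoxy)benzofuran-2(3H)-one | O=C1Cc2ccc(OCOC)cc2O1 | intermediate
12 | disodium 2-[4-(methoxymethoxy)-2-oxidophenyl]acetate (formed in the flask) | [Na+].[Na+].[O-]C(=O)Cc1ccc(OCOC)cc1[O-] | intermediate
13 | 2-[2-(benzyloxy)-4-(methoxymethoxy)phenyl]acetic acid | OC(=O)Cc1ccc(OCOC)cc1OCc1ccccc1 | intermediate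
14 | (4R)-4-benzyl-1,3-oxazolidin-2-one | O=C1N[C@H](Cc2ccccc2)CO1 | starting material
15 | 2-[2-(benzyloxy)-4-(methoxymethoxy)phenyl]acetic pivalic anhydride (formed in the flask) | CC(C)(C)C(=O)OC(=O)Cc1ccc(OCOC)cc1OCc1ccccc1 | intermediate
16 | (4R)-4-benzyl-3-{2-[2-(benzyloxy)-4-(methoxymethoxy)phenyl]acetyl}-1,3-oxazolidin-2-one | O=C(Cc1ccc(OCOC)cc1OCc1ccccc1)N1[C@H](Cc2ccccc2)COC1=O | intermediate
17 | sodium (Z)-enolate of imide 16 (formed in the flask) | [Na+].[O-]/C(=C\c1ccc(OCOC)cc1OCc1ccccc1)N1[C@H](Cc2ccccc2)COC1=O | intermediate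
18 | (4R)-4-benzyl-3-{(2R)-3-[2-(allyloxy)-3-bromo-6-methoxy-4-(methoxymethoxy)phenyl]-2-[2-(benzyloxy)-4-(methoxymethoxy)phenyl]propanoyl}-1,3-oxazolidin-2-one | O=C([C@H](Cc1c(OC)cc(OCOC)c(Br)c1OCC=C)c1ccc(OCOC)cc1OCc1ccccc1)N1[C@H](Cc2ccccc2)COC1=O | intermediate
19 | (2R)-3-[2-(allyloxy)-3-bromo-6-methoxy-4-(methoxymethoxy)phenyl]-2-[2-(benzyloxy)-4-(methoxymethoxy)phenyl]propan-1-ol | OC[C@H](Cc1c(OC)cc(OCOC)c(Br)c1OCC=C)c1ccc(OCOC)cc1OCc1ccccc1 | intermediate
20 | 2-{(2R)-2-[2-(benzyloxy)-4-(methoxymethoxy)phenyl]-3-hydroxypropyl}-6-bromo-3-methoxy-5-(methoxymethoxy)phenol | OC[C@H](Cc1c(OC)cc(OCOC)c(Br)c1O)c1ccc(OCOC)cc1OCc1ccccc1 | intermediate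
21 | (3R)-3-[2-(benzyloxy)-4-(methoxymethoxy)phenyl]-8-bromo-5-methoxy-7-(methoxymethoxy)chroman | COc1cc(OCOC)c(Br)c2c1C[C@H](c1ccc(OCOC)cc1OCc1ccccc1)CO2 | intermediate
22 | C8 aryllithium derived from 21 (formed in the flask) | COc1cc(OCOC)c([Li])c2c1C[C@H](c1ccc(OCOC)cc1OCc1ccccc1)CO2 | intermediate
23 | (3R)-3-[2-(benzyloxy)-4-(methoxymethoxy)phenyl]-5-methoxy-7-(methoxymethoxy)chroman-8-carbaldehyde | COc1cc(OCOC)c(C=O)c2c1C[C@H](c1ccc(OCOC)cc1OCc1ccccc1)CO2 | intermediate
24 | (3R)-3-[2-hydroxy-4-(methoxymethoxy)phenyl]-5-methoxy-7-(methoxymethoxy)chroman-8-carbaldehyde | COc1cc(OCOC)c(C=O)c2c1C[C@H](c1ccc(OCOC)cc1O)CO2 | intermediate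
25 | 3-chloro-3-methylbut-1-yne | CC(C)(Cl)C#C | starting material
26 | (3R)-5-methoxy-7-(methoxymethoxy)-3-[4-(methoxymethoxy)-2-(2-methylbut-3-yn-2-yloxy)phenyl]chroman-8-carbaldehyde | COc1cc(OCOC)c(C=O)c2c1C[C@H](c1ccc(OCOC)cc1OC(C)(C)C#C)CO2 | intermediate
27 | C3'-(3-methylbuta-1,2-dienyl)cyclohexa-2,4-dienone from the [3,3] shift (formed in the flask; C3' configuration undefined) | COc1cc(OCOC)c(C=O)c2c1C[C@H](C1=CC=C(OCOC)C(C=C=C(C)C)C1=O)CO2 | intermediate
28 | (3R)-3-[2-hydroxy-4-(methoxymethoxy)-3-(3-methylbuta-1,2-dienyl)phenyl]-5-methoxy-7-(methoxymethoxy)chroman-8-carbaldehyde (formed in the flask) | COc1cc(OCOC)c(C=O)c2c1C[C@H](c1ccc(OCOC)c(C=C=C(C)C)c1O)CO2 | intermediate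
29 | o-quinone methide with a 3-methylbut-2-enylidene group at C3' (formed in the flask) | COc1cc(OCOC)c(C=O)c2c1C[C@H](C1=CC=C(OCOC)C(=CC=C(C)C)C1=O)CO2 | intermediate
30 | (3R)-5-methoxy-7-(methoxymethoxy)-3-[5-(methoxymethoxy)-2,2-dimethyl-2H-chromen-8-yl]chroman-8-carbaldehyde | COc1cc(OCOC)c(C=O)c2c1C[C@H](c1ccc(OCOC)c3c1OC(C)(C)C=C3)CO2 | intermediate
31 | (3R)-7-hydroxy-3-(5-hydroxy-2,2-dimethyl-2H-chromen-8-yl)-5-methoxychroman-8-carbaldehyde | COc1cc(O)c(C=O)c2c1C[C@H](c1ccc(O)c3c1OC(C)(C)C=C3)CO2 | target

Total step count: 19 (fragment A steps 1–6, fragment B steps 7–10, steps 11–19 after the coupling).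
Longest linear sequence: 15 steps (steps 1–6 and 11–19).

Steps most likely to fail

Step 18. The cascade may stall or divert in three ways: slow enolisation of the crowded dienone, thermal loss of the tertiary ether by elimination, or oligomerisation of the quinone methide at the temperature needed. The fallback sets out from 26 and comes back at 30. Semi-hydrogenation of the alkyne over Pd/CaCO3–Pb(OAc)2 with quinoline gives the 1,1-dimethylallyl ether F1. An aromatic Claisen rearrangement then gives the C3'-prenylphenol F2. It runs at lower temperature than the propargyl variant and again finds only C3' open. Dehydrogenative cyclisation with DDQ in toluene closes the pyran ring through the same quinone methide 29.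

Step 11. Bromide 8 may ionise and oligomerise before the enolate captures it, and incomplete facial shielding would erode the configuration at C3. The fallback sets out from salicylaldehyde 4 and acid 13 and comes back at 21, so steps 4–6 and 10–14 are left out.
- A Perkin-type condensation (Ac2O, Et3N, 100 °C) gives the 3-arylcoumarin F3.
- i-Bu2AlH reduces the lactone to the (Z)-allylic alcohol phenol F4.
- Intramolecular Mitsunobu etherification gives the isoflav-3-ene F5.
- Asymmetric hydrogenation of the trisubstituted alkene with [Ir(cod)(t-Bu-PHOX)][B(C6H3(CF3)2)4] under H2 sets C3 catalytically. The ligand enantiomer is chosen for the 3R product, and the aryl bromide and the benzyl ether are inert to this homogeneous catalyst.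

Step 17. O-Alkylation of the hindered phenoxide next to the chroman may be slower than elimination or solvolysis of the tertiary chloride. The fallback sets out from 24 and comes back at 30. The phenol is turned into its titanium phenoxide with Ti(OEt)4 in toluene and heated with 3-methylbut-2-enal. Ortho-hydroxyalkylation at C3', the only free ortho carbon, followed by loss of water gives quinone methide 29, which closes by the same oxa-6π step. This detour makes no compound outside the list (entry F0).

Further compounds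
F1 | step 18 | (3R)-5-methoxy-7-(methoxymethoxy)-3-[4-(methoxymethoxy)-2-(2-methylbut-3-en-2-yloxy)phenyl]chroman-8-carbaldehyde | COc1cc(OCOC)c(C=O)c2c1C[C@H](c1ccc(OCOC)cc1OC(C)(C)C=C)CO2
F2 | step 18 | (3R)-3-[2-hydroxy-4-(methoxymethoxy)-3-(3-methylbut-2-en-1-yl)phenyl]-5-methoxy-7-(methoxymethoxy)chroman-8-carbaldehyde | COc1cc(OCOC)c(C=O)c2c1C[C@H](c1ccc(OCOC)c(CC=C(C)C)c1O)CO2
F3 | step 11 | 3-[2-(benzyloxy)-4-(methoxymethoxy)phenyl]-8-bromo-5-methoxy-7-(methoxymethoxy)-2H-chromen-2-one | COc1cc(OCOC)c(Br)c2c1C=C(c1ccc(OCOC)cc1OCc1ccccc1)C(=O)O2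
F4 | step 11 | 2-{(Z)-2-[2-(benzyloxy)-4-(methoxymethoxy)phenyl]-3-hydroxyprop-1-enyl}-6-bromo-3-methoxy-5-(methoxymethoxy)phenol | COc1cc(OCOC)c(Br)c(O)c1/C=C(\CO)c1ccc(OCOC)cc1OCc1ccccc1
F5 | step 11 | 3-[2-(benzyloxy)-4-(methoxymethoxy)phenyl]-8-bromo-5-methoxy-7-(methoxymethoxy)-2H-chromene | COc1cc(OCOC)c(Br)c2c1C=C(c1ccc(OCOC)cc1OCc1ccccc1)CO2
F0 | step 17 | none | none
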